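**Strategy.** Ring A (C1, C10–C14) is disconnected to a cyclohexa-2,4-dienone whose C2 oxygen carries a propanoate; the ester supplies C11, C12 and C20. An intramolecular inverse-demand Diels–Alder reaction of its ketene silyl acetal forges C10–C11 and C12–C13 at once, exploiting the 1,5-relationship of O2 and the C12 carbonyl; the tether fixes C10 relative to the quaternary C1. The dienone ring atoms later become C1, C14, C13 and, after retro-Claisen cleavage of C13–C8, the C10–C9–C8 chain. A Nozaki–Hiyama–Kishi/lactonisation sequence, a second Nozaki–Hiyama–Kishi closure of the ten-membered ring at C2–C3 and a late ene chlorination complete the target.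

Key step: step 6

Remark: atom numbers in names and explanations are those of the target (briarane numbering): ring A = C1, C10, C11, C12, C13, C14; C15 = methyl on C1; C20 = methyl on C11; C2–C9 complete the ten-membered ring; C16 on C5; C17 (methyl C18) and C19 are lactone carbons.
Remark (assumption): a ketoreductase with the required sense of desymmetrisation is taken to be available from a commercial screening panel.

Step 1
Reactants: 1 2-methylcyclohexane-1,3-dione
Product: 2 2-(hydroxymethyl)-2-methylcyclohexane-1,3-dione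
Conditions: 37% aq. HCHO, NaHCO3 (cat.), THF/H2O, rt
Reagents that add atoms: formaldehyde, C=O
Why: Aldol hydroxymethylation at the only acidic carbon of the 1,3-dione; no stereocentre is formed.

Step 2
Reactants: 2 2-(hydroxymethyl)-2-methylcyclohexane-1,3-dione
Product: 3 (1-methyl-2,6-dioxocyclohexyl)methyl propanoate
Conditions: EtCOCl, pyridine, CH2Cl2, 0 °C
Reagents that add atoms: propanoyl chloride, CCC(Cl)=O
Why: O-acylation of the primary alcohol installs the tether that carries C11, C12 and C20.

Step 3
Reactants: 3 (1-methyl-2,6-dioxocyclohexyl)methyl propanoate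
Product: 4 [(1R,2R)-2-hydroxy-1-methyl-6-oxocyclohexyl]methyl propanoate
Conditions: ketoreductase, NADP+ (cat.), i-PrOH, phosphate buffer pH 7, 30 °C
Reagents that add atoms: none
Why: Enzymatic (ketoreductase) desymmetrising reduction of the prochiral 2,2-disubstituted 1,3-dione should reduce only the carbonyl that makes the quaternary carbon (future C1) R; the carbinol configuration is of no consequence because that carbon becomes sp2 in step 5.

Step 4
Reactants: 4 [(1R,2R)-2-hydroxy-1-methyl-6-oxocyclohexyl]methyl propanoate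
Product: 5 [(1R,2R)-1-methyl-2-(methylsulfonyloxy)-6-oxocyclohexyl]methyl propanoate
Conditions: MsCl, Et3N, CH2Cl2, 0 °C
Reagents that add atoms: methanesulfonyl chloride, CS(=O)(=O)Cl
Why: Mesylation turns the secondary hydroxyl into a leaving group for the later 1,4-elimination.

Step 5
Reactants: 5 [(1R,2R)-1-methyl-2-(methylsulfonyloxy)-6-oxocyclohexyl]methyl propanoate
Product: 7 [(1S)-1-methyl-6-oxocyclohexa-2,4-dien-1-yl]methyl propanoate, via mesyloxy enone 6 (not isolated)
Conditions: IBX, DMSO, 65 °C; then DBU, CH2Cl2, 0 °C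
Reagents that add atoms: none
Why: IBX dehydrogenation on the only enolisable side of the ketone gives the enone, and DBU then removes a γ-proton so that the δ-mesylate leaves in a vinylogous E1cB (1,4-) elimination; the dienone is used at once in dilute solution because such dienones dimerise.

Step 6
Reactants: 7 [(1S)-1-methyl-6-oxocyclohexa-2,4-dien-1-yl]methyl propanoate
Product: 9 tricyclic silyl ketal (oxa-twistenone), via ketene silyl acetal 8 (not isolated)
Conditions: LiN(SiMe3)2, TBSCl, HMPA, THF, −78 °C; then toluene, 80 °C (5 mM)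
Reagents that add atoms: tert-butyldimethylsilyl chloride, CC(C)(C)[Si](C)(C)Cl
Why: The lithium amide with HMPA converts the propanoate into its (Z)-ketene silyl acetal 8 (methyl cis to OSi), whose electron-rich C11=C12 bond adds across C10 and C13 of the electron-poor 2,4-dienone in an intramolecular inverse-electron-demand Diels–Alder reaction, asynchronous with C10–C11 bonding in advance. The closest known reaction types are the intramolecular Diels–Alder reactions of 6-tethered cyclohexa-2,4-dienones and the [4+2] additions of ketene acetals to electron-poor dienes. The cycloaddition closes ring A (C1, C10, C11, C12, C13, C14) inside a bicyclo[2.2.2]octenone; with respect to the tether the first bond closes a six-membered ring by 6-exo attack on C10 and the second completes an oxa-twistane cage. C10 and C13 are set by the tether, which can deliver the dienophile only to the dienone face that carries C2, so both follow from C1; C11 follows from the ketene acetal geometry by suprafacial addition (methyl towards the etheno bridge, also the more stable position), and C12 is a ketal carbon whose configuration is lost later. The step needs the bridged regiochemistry (C11 to C10, C12 to C13) instead of the fused alternative, and the polarity of the partners secures it, since the nucleophilic β-carbon C11 of the ketene acetal can bond only to the electrophilic δ-carbon C10 of the dienone.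

Step 7
Reactants: 9 tricyclic silyl ketal (oxa-twistenone)
Product: 11 bicyclo[2.2.2]octenone diol, via silyl ketal alcohol 10 (not isolated)
Conditions: NaBH4, MeOH/THF, −20 °C; then 1 M HCl, THF, 0 °C
Reagents that add atoms: none
Why: Hydride should attack the C14 ketone from the side of the etheno bridge because the other face is covered by the C2–O–C12 bridge, which places the 14-oxygen cis to C2 (14S); dilute acid then cleaves the labile silyl ketal to the C12 ketone and the C2 alcohol.

Step 8
Reactants: 11 bicyclo[2.2.2]octenone diol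
Product: 12 bis(tert-butyldimethylsilyl) ether of 11
Conditions: TBSOTf (2.5 equiv), 2,6-lutidine, CH2Cl2, −78 to 0 °C
Reagents that add atoms: tert-butyldimethylsilyl trifluoromethanesulfonate, CC(C)(C)[Si](C)(C)OS(=O)(=O)C(F)(F)F
Why: Silylation protects the primary C2 and the hindered C14 hydroxyls; with the hindered base the ketone is not enol-silylated.

Step 9
Reactants: 12 bis(tert-butyldimethylsilyl) ether of 11
Product: 13 cis-diol of the former etheno bridge
Conditions: OsO4 (5 mol %), NMO, acetone/H2O, rt
Reagents that add atoms: N-methylmorpholine N-oxide, C[N+]1([O-])CCOCC1; water, O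
Why: Catalytic syn-dihydroxylation (Upjohn) of the strained bridge alkene from its less hindered face; the diol configuration is irrelevant because both carbinols are oxidised next.

Step 10
Reactants: 13 cis-diol of the former etheno bridge
Product: 14 bicyclo[2.2.2]octane-2,5,6-trione (C9 and C8 ketones beside the C12 ketone)
Conditions: (COCl)2, DMSO, CH2Cl2, −78 °C; then Et3N
Reagents that add atoms: none
Why: Swern oxidation converts the vicinal diol into the 1,2-diketone without C–C cleavage; no stereocentre is touched.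

Step 11
Reactants: 14 bicyclo[2.2.2]octane-2,5,6-trione
Product: 16 (9S)-α-hydroxy methyl ester on ring A, via α-keto ester 15 (not isolated)
Conditions: NaOMe (0.2 equiv), MeOH/THF, −40 °C; then NaBH4, −78 °C
Reagents that add atoms: methanol, CO
Why: Methoxide adds to the more electrophilic C8 carbonyl of the non-enolisable tricarbonyl array and the adduct fragments by retro-Claisen cleavage of C13–C8 (C13 leaves as the C12 enolate and becomes CH2), opening the bicycle to ring A with a C10-bound α-keto ester; NaBH4 at −78 °C should then reduce only the activated C9 ketone, anti to the quaternary C1 (Felkin–Anh), to the 9S alcohol.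

Step 12
Reactants: 16 (9S)-α-hydroxy methyl ester on ring A
Product: 17 bridged methyl ketal (O9–C12 link)
Conditions: HC(OMe)3, CSA (cat.), CH2Cl2, 0 °C
Reagents that add atoms: trimethyl orthoformate, COC(OC)OC
Why: Acid-catalysed ketalisation in which the 9-hydroxyl and one methoxy group capture the C12 ketone as a bridged mixed ketal (6-oxabicyclo[3.2.1]octane), masking both groups at once; the bridge can form only on the face of ring A that carries C9, which fixes C12.

Step 13
Reactants: 17 bridged methyl ketal
Product: 18 β-keto ester (C8 ketone, C17 methyl, C19 methyl ester)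
Conditions: methyl propanoate, LiN(iPr)2, THF, −78 to −30 °C; AcOH quench
Reagents that add atoms: methyl propanoate, CCC(=O)OC
Why: Crossed Claisen condensation of the activated α-alkoxy ester with the lithium enolate of methyl propanoate adds C17, C18 and C19; C17 forms as an epimer mixture that is planarised in the next step.

Step 14
Reactants: 18 β-keto ester
Product: 19 (Z)-enol triflate (OTf on C8 cis to the ester)
Conditions: NaH, THF, 0 °C; then PhNTf2, 0 °C to rt
Reagents that add atoms: N-phenylbis(trifluoromethanesulfonimide), O=S(=O)(N(c1ccccc1)S(=O)(=O)C(F)(F)F)C(F)(F)F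
Why: O-triflation of the chelated sodium enolate of the β-keto ester should give the (Z)-enol triflate, the geometry needed for lactonisation after coupling.

Step 15
Reactants: 20 (Z)-3-methylpent-2-en-4-yn-1-ol
Product: 21 (Z)-3-methylpent-2-en-4-ynal
Conditions: MnO2, CH2Cl2, rt
Reagents that add atoms: none
Why: Selective oxidation of the allylic alcohol with MnO2 under neutral conditions keeps the Z geometry; the aldehyde is used directly.

Step 16
Reactants: 19 (Z)-enol triflate; 21 (Z)-3-methylpent-2-en-4-ynal
Product: 23 butenolide with the enynyl chain at C7, via hydroxy enoate 22 (not isolated)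
Conditions: CrCl2 (4 equiv), NiCl2 (2 mol %), chiral oxazoline–sulfonamide ligand, Et3N, THF, rt; then PPTS (cat.), CH2Cl2
Reagents that add atoms: none
Why: Nozaki–Hiyama–Kishi coupling of the alkenyl triflate with the aldehyde forms C7–C8 with retention of alkene geometry, so the new C7 oxygen sits cis to the ester and lactonises to the butenolide; C7 is set by the chiral ligand on chromium (reagent control).

Step 17
Reactants: 23 butenolide
Product: 24 8,17-epoxy lactone
Conditions: t-BuOOH, n-BuLi, THF, −20 °C
Reagents that add atoms: tert-butyl hydroperoxide, CC(C)(C)OO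
Why: Nucleophilic (Weitz–Scheffer type) epoxidation with lithium tert-butylperoxide, which should add to C8 anti to the C7 side chain, so the epoxide oxygen ends up cis to H7 as the 8-oxygen of the target requires.

Step 18
Reactants: 24 8,17-epoxy lactone
Product: 25 8-hydroxy lactone (C18 methyl cis to 8-OH)
Conditions: SmI2 (2.5 equiv), MeOH, THF, −78 °C
Reagents that add atoms: none
Why: SmI2 cleaves the Cα–O bond of the α,β-epoxy lactone and leaves the tertiary 8-hydroxyl with its configuration; protonation of the samarium enolate anti to the C8 alkoxide should place C18 cis to the hydroxyl, which is also the more stable C17 epimer.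

Step 19
Reactants: 25 8-hydroxy lactone
Product: 26 9-hydroxy 12-ketone
Conditions: PPTS, acetone/H2O, rt
Reagents that add atoms: water, O
Why: Mild acid hydrolysis of the bridged mixed ketal releases the C12 ketone and the 9-hydroxyl while the silyl ethers persist.

Step 20
Reactants: 26 9-hydroxy 12-ketone
Product: 27 9-acetate
Conditions: Ac2O, DMAP (cat.), pyridine, CH2Cl2, 0 °C
Reagents that add atoms: acetic anhydride, CC(=O)OC(C)=O
Why: Acetylation of the only free secondary alcohol; the tertiary 8-hydroxyl is inert under these conditions.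

Step 21
Reactants: 27 9-acetate
Product: 28 iodoalkyne
Conditions: NIS, AgNO3 (10 mol %), acetone, rt, dark
Reagents that add atoms: N-iodosuccinimide, O=C1CCC(=O)N1I
Why: Silver-catalysed iodination of the terminal alkyne via the silver acetylide; the alkenes are not touched.

Step 22
Reactants: 28 iodoalkyne
Product: 29 (3Z,5Z)-dienyl iodide
Conditions: 2-nitrobenzenesulfonohydrazide, Et3N, THF/i-PrOH, rt
Reagents that add atoms: none
Why: Diimide generated in the flask reduces the iodoalkyne by syn delivery of hydrogen to the (Z)-iodoalkene and leaves the trisubstituted alkene alone.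

Step 23
Reactants: 29 (3Z,5Z)-dienyl iodide
Product: 30 2,14-diol
Conditions: HF·pyridine, pyridine, THF, 0 to 40 °C
Reagents that add atoms: none
Why: Buffered fluoride removes both silyl ethers without touching the acetate, the lactone or the iodide.

Step 24
Reactants: 30 2,14-diol
Product: 31 C2 aldehyde
Conditions: TEMPO (10 mol %), PhI(OAc)2, CH2Cl2, rt
Reagents that add atoms: none
Why: The oxoammonium oxidation is selective for the primary alcohol over the hindered secondary 14-hydroxyl and the tertiary 8-hydroxyl.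

Step 25
Reactants: 31 C2 aldehyde
Product: 32 14-butanoate
Conditions: (n-PrCO)2O, DMAP (cat.), pyridine, CH2Cl2, 0 °C
Reagents that add atoms: butanoic anhydride, CCCC(=O)OC(=O)CCC
Why: DMAP-catalysed acylation of the remaining secondary alcohol installs the butanoate under conditions too mild for β-elimination from the C12 ketone.

Step 26
Reactants: 32 14-butanoate
Product: 33 macrocyclic 2-alcohol (ten-membered ring closed)
Conditions: CrCl2 (10 equiv), NiCl2 (1 mol %), DMSO, rt, 2 mM
Reagents that add atoms: none
Why: Intramolecular Nozaki–Hiyama–Kishi reaction of the (Z)-alkenyl iodide with the aldehyde closes the ten-membered ring at C2–C3 with retention of the Z geometry and without touching the C12 ketone; C2 is set in the ring-closing transition state and is expected to be S as drawn.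

Step 27
Reactants: 33 macrocyclic 2-alcohol
Product: 34 2,9-diacetate with the (3Z,5Z)-diene
Conditions: Ac2O, DMAP (cat.), pyridine, CH2Cl2, 0 °C
Reagents that add atoms: acetic anhydride, CC(=O)OC(C)=O
Why: Acetylation of the allylic 2-hydroxyl; the tertiary 8-hydroxyl stays free.

Step 28
Reactants: 34 2,9-diacetate
Product: 35 CNP0283653.1 (target)
Conditions: NCS, PhSeCl (10 mol %), CH2Cl2, rt
Reagents that add atoms: N-chlorosuccinimide, O=C1CCC(=O)N1Cl
Why: Selenium-catalysed ene-type allylic chlorination of the trisubstituted C5=C6 alkene puts chlorine on C6 and moves the double bond to C5=C16; attack on the exposed face of the ring alkene should give the 6S chloride, and the acetoxy-deactivated C3=C4 alkene is spared.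

Compounds
1 | 2-methylcyclohexane-1,3-dione | CC1C(=O)CCCC1=O | starting material
2 | 2-(hydroxymethyl)-2-methylcyclohexane-1,3-dione | CC1(CO)C(=O)CCCC1=O | intermediate
3 | (1-methyl-2,6-dioxocyclohexyl)methyl propanoate | CCC(=O)OCC1(C)C(=O)CCCC1=O | intermediate
4 | [(1R,2R)-2-hydroxy-1-methyl-6-oxocyclohexyl]methyl propanoate | C[C@@]1(COC(=O)CC)[C@H](O)CCCC1=O | intermediate
5 | [(1R,2R)-1-methyl-2-(methylsulfonyloxy)-6-oxocyclohexyl]methyl propanoate | C[C@@]1(COC(=O)CC)[C@H](OS(C)(=O)=O)CCCC1=O | intermediate
6 | [(1R,6R)-1-methyl-6-(methylsulfonyloxy)-2-oxocyclohex-3-en-1-yl]methyl propanoate | C[C@@]1(COC(=O)CC)[C@H](OS(C)(=O)=O)CC=CC1=O | intermediate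
7 | [(1S)-1-methyl-6-oxocyclohexa-2,4-dien-1-yl]methyl propanoate | C[C@@]1(COC(=O)CC)C=CC=CC1=O | intermediate
8 | (Z)-ketene tert-butyldimethylsilyl acetal of 7 (C20 methyl cis to OSi) | C/C=C(\O[Si](C)(C)C(C)(C)C)OC[C@]1(C)C=CC=CC1=O | intermediate
9 | tricyclic silyl ketal: bicyclo[2.2.2]octenone with C14 ketone and C8=C9 bridge, C12 bearing OTBS and tied to C2 through oxygen, C15 and C20 syn to the etheno bridge | C[C@@]12CO[C@@]3(O[Si](C)(C)C(C)(C)C)[C@H](C)[C@@H]1C=C[C@H]3C2=O | intermediate
10 | 14-alcohol of 9 (14-OH cis to C2) | C[C@@]12CO[C@@]3(O[Si](C)(C)C(C)(C)C)[C@H](C)[C@@H]1C=C[C@H]3[C@@H]2O | intermediate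
11 | 7-hydroxy-8-(hydroxymethyl)-3,8-dimethylbicyclo[2.2.2]oct-5-en-2-one (both methyls syn to C5=C6, 7-OH and 8-CH2OH anti to it) | C[C@@]1(CO)[C@H]2C=C[C@@H]([C@@H]1O)C(=O)[C@@H]2C | intermediate
12 | bis(tert-butyldimethylsilyl) ether of 11 | C[C@@]1(CO[Si](C)(C)C(C)(C)C)[C@H]2C=C[C@@H]([C@@H]1O[Si](C)(C)C(C)(C)C)C(=O)[C@@H]2C | intermediate
13 | 5,6-cis-diol of 12 (hydroxyls on the face syn to the C7–C8 bridge) | C[C@@]1(CO[Si](C)(C)C(C)(C)C)[C@H]2[C@@H](O)[C@@H](O)[C@@H]([C@@H]1O[Si](C)(C)C(C)(C)C)C(=O)[C@@H]2C | intermediate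
14 | 5,6-dioxo compound (bicyclo[2.2.2]octane-2,5,6-trione) | C[C@@]1(CO[Si](C)(C)C(C)(C)C)[C@H]2C(=O)C(=O)[C@@H]([C@@H]1O[Si](C)(C)C(C)(C)C)C(=O)[C@@H]2C | intermediate
15 | ring A α-keto ester (C10 bears COCO2Me; C12 ketone; 14-OTBS; C1 bears CH3 and CH2OTBS) | C[C@@]1(CO[Si](C)(C)C(C)(C)C)[C@@H](C(=O)C(=O)OC)[C@@H](C)C(=O)C[C@@H]1O[Si](C)(C)C(C)(C)C | intermediate
16 | (9S)-α-hydroxy ester of ring A | C[C@@]1(CO[Si](C)(C)C(C)(C)C)[C@@H]([C@H](O)C(=O)OC)[C@@H](C)C(=O)C[C@@H]1O[Si](C)(C)C(C)(C)C | intermediate
17 | bridged methyl ketal (O9 bonded to C12, which also bears OMe), methyl ester at C8 | C[C@@]1(CO[Si](C)(C)C(C)(C)C)[C@H]2[C@@H](C(=O)OC)O[C@@](OC)(C[C@@H]1O[Si](C)(C)C(C)(C)C)[C@@H]2C | intermediate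
18 | β-keto ester (C8 ketone, C17 methyl, C19 methyl ester; C17 epimers) | C[C@@]1(CO[Si](C)(C)C(C)(C)C)[C@H]2[C@@H](C(=O)C(C)C(=O)OC)O[C@@](OC)(C[C@@H]1O[Si](C)(C)C(C)(C)C)[C@@H]2C | intermediate
19 | (Z)-enol triflate of 18 (OTf on C8 cis to CO2Me) | C[C@@]1(CO[Si](C)(C)C(C)(C)C)[C@H]2[C@@H](/C(OS(=O)(=O)C(F)(F)F)=C(\C)C(=O)OC)O[C@@](OC)(C[C@@H]1O[Si](C)(C)C(C)(C)C)[C@@H]2C | intermediate
20 | (Z)-3-methylpent-2-en-4-yn-1-ol | C#C/C(C)=C\CO | starting material
21 | (Z)-3-methylpent-2-en-4-ynal | C#C/C(C)=C\C=O | intermediate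
22 | hydroxy enoate (C7 carbinol cis to CO2Me on the C8=C17 alkene) | C[C@@]1(CO[Si](C)(C)C(C)(C)C)[C@H]2[C@@H](/C([C@@H](O)/C=C(/C)C#C)=C(\C)C(=O)OC)O[C@@](OC)(C[C@@H]1O[Si](C)(C)C(C)(C)C)[C@@H]2C | intermediate
23 | butenolide (C8=C17) with the (Z)-enynyl chain at C7 | C[C@@]1(CO[Si](C)(C)C(C)(C)C)[C@H]2[C@@H](C3=C(C)C(=O)O[C@H]3/C=C(/C)C#C)O[C@@](OC)(C[C@@H]1O[Si](C)(C)C(C)(C)C)[C@@H]2C | intermediate
24 | 8,17-epoxy lactone (epoxide oxygen trans to C6) | C[C@@]1(CO[Si](C)(C)C(C)(C)C)[C@H]2[C@@H]([C@@]34O[C@]3(C)C(=O)O[C@H]4/C=C(/C)C#C)O[C@@](OC)(C[C@@H]1O[Si](C)(C)C(C)(C)C)[C@@H]2C | intermediate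
25 | 8-hydroxy lactone (C18 cis to 8-OH, 8-OH cis to H7) | C[C@@]1(CO[Si](C)(C)C(C)(C)C)[C@H]2[C@@H]([C@@]3(O)[C@H](C)C(=O)O[C@H]3/C=C(/C)C#C)O[C@@](OC)(C[C@@H]1O[Si](C)(C)C(C)(C)C)[C@@H]2C | intermediate
26 | 9-hydroxy 12-ketone (ketal removed) | C[C@@]1(CO[Si](C)(C)C(C)(C)C)[C@@H]([C@H](O)[C@@]2(O)[C@H](C)C(=O)O[C@H]2/C=C(/C)C#C)[C@@H](C)C(=O)C[C@@H]1O[Si](C)(C)C(C)(C)C | intermediate
27 | 9-acetate of 26 | C[C@@]1(CO[Si](C)(C)C(C)(C)C)[C@@H]([C@H](OC(C)=O)[C@@]2(O)[C@H](C)C(=O)O[C@H]2/C=C(/C)C#C)[C@@H](C)C(=O)C[C@@H]1O[Si](C)(C)C(C)(C)C | intermediate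
28 | iodoalkyne of 27 | C[C@@]1(CO[Si](C)(C)C(C)(C)C)[C@@H]([C@H](OC(C)=O)[C@@]2(O)[C@H](C)C(=O)O[C@H]2/C=C(/C)C#CI)[C@@H](C)C(=O)C[C@@H]1O[Si](C)(C)C(C)(C)C | intermediate
29 | (3Z,5Z)-dienyl iodide | C[C@@]1(CO[Si](C)(C)C(C)(C)C)[C@@H]([C@H](OC(C)=O)[C@@]2(O)[C@H](C)C(=O)O[C@H]2/C=C(/C)\C=C/I)[C@@H](C)C(=O)C[C@@H]1O[Si](C)(C)C(C)(C)C | intermediate
30 | 2,14-diol of 29 | C[C@@]1(CO)[C@@H]([C@H](OC(C)=O)[C@@]2(O)[C@H](C)C(=O)O[C@H]2/C=C(/C)\C=C/I)[C@@H](C)C(=O)C[C@@H]1O | intermediate
31 | C2 aldehyde with free 14-OH | C[C@@]1(C=O)[C@@H]([C@H](OC(C)=O)[C@@]2(O)[C@H](C)C(=O)O[C@H]2/C=C(/C)\C=C/I)[C@@H](C)C(=O)C[C@@H]1O | intermediate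
32 | C2 aldehyde 14-butanoate (seco compound) | C[C@@]1(C=O)[C@@H]([C@H](OC(C)=O)[C@@]2(O)[C@H](C)C(=O)O[C@H]2/C=C(/C)\C=C/I)[C@@H](C)C(=O)C[C@@H]1OC(=O)CCC | intermediate
33 | macrocyclic (2S)-alcohol with (3Z,5Z)-diene and C16 methyl | O[C@H]1/C=C\C(C)=C/[C@@H]2OC(=O)[C@@H](C)[C@]2(O)[C@@H](OC(C)=O)[C@H]3[C@@H](C)C(=O)C[C@H](OC(=O)CCC)[C@]13C | intermediate
34 | 2,9-diacetate of 33 | CC(=O)O[C@H]1/C=C\C(C)=C/[C@@H]2OC(=O)[C@@H](C)[C@]2(O)[C@@H](OC(C)=O)[C@H]3[C@@H](C)C(=O)C[C@H](OC(=O)CCC)[C@]13C | intermediate
35 | CNP0283653.1 | C=C1/C=C\[C@H](OC(C)=O)[C@]2(C)[C@H]([C@@H](C)C(=O)C[C@@H]2OC(=O)CCC)[C@H](OC(C)=O)[C@@]2(O)[C@H](C)C(=O)O[C@H]2[C@H]1Cl | target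

Total step count: 28. Longest linear sequence: 27 steps (steps 1–14 and 16–28; step 15 prepares the side-chain aldehyde).

Steps most likely to fail

Step 6. The cycloaddition may stop after the first C–C bond (conjugate addition followed by silyl transfer), or the dienone may dimerise before the strained bridged transition state is reached. The fallback forms the two bonds one after the other and sets out from 7. LiN(SiMe3)2 in THF at −78 °C without silyl chloride should trigger the intramolecular Michael addition of the ester enolate to C10; protonation gives the cis-fused δ-lactone F1. LiN(iPr)2 at −78 °C then removes the doubly activated C13 proton, and the enolate adds across the ring to the lactone carbonyl (Dieckmann-type addition). Trapping of the lithium hemiketal alkoxide with TBSOTf returns to 9.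

Step 26. The ring closure may show poor facial selectivity at the aldehyde and give mainly the wrong C2 carbinol. The fallback sets out from 32 and sets C2 by reagent control after the ring is closed. The closure is run as before and the carbinol mixture is oxidised with MnO2 (allylic alcohols only) to the macrocyclic dienone F2. Corey–Bakshi–Shibata reduction of F2 with the oxazaborolidine catalyst and catecholborane at −78 °C, which should prefer the conjugated ketone over the flanked C12 ketone, returns to 33.

Step 28. Chlorine may enter on the wrong face of C5=C6, attack the other alkene, or end up on C16 by allylic transposition. The fallback sets out from 34 and separates the C–O bond formation from the chlorination. A Schenck ene reaction with singlet oxygen (O2, tetraphenylporphyrin, hν, CH2Cl2, 0 °C) places oxygen on C6 and moves the double bond to C5=C16, giving the hydroperoxide F3. PPh3 reduces F3 to the allylic alcohol F4, and an Appel chlorination (PPh3, CCl4, inversion) returns to 35. If the ene reaction gives the other C6 epimer, thionyl chloride with retention would be used instead.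

Further compounds
F1 | step 6 | cis-fused δ-lactone from the intramolecular Michael addition (C10–C11 bond formed, β,γ-unsaturated C14 ketone) | C[C@@]12COC(=O)[C@H](C)[C@@H]1C=CCC2=O
F2 | step 26 | macrocyclic dienone (2-oxo analogue of 33) | O=C1/C=C\C(C)=C/[C@@H]2OC(=O)[C@@H](C)[C@]2(O)[C@@H](OC(C)=O)[C@H]3[C@@H](C)C(=O)C[C@H](OC(=O)CCC)[C@]13C
F3 | step 28 | C6 hydroperoxide with C5=C16 exocyclic alkene (C6 configuration opposite to that of the chloride) | C=C1/C=C\[C@H](OC(C)=O)[C@]2(C)[C@H]([C@@H](C)C(=O)C[C@@H]2OC(=O)CCC)[C@H](OC(C)=O)[C@@]2(O)[C@H](C)C(=O)O[C@H]2[C@@H]1OO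
F4 | step 28 | C6 allylic alcohol from F3 | C=C1/C=C\[C@H](OC(C)=O)[C@]2(C)[C@H]([C@@H](C)C(=O)C[C@@H]2OC(=O)CCC)[C@H](OC(C)=O)[C@@]2(O)[C@H](C)C(=O)O[C@H]2[C@@H]1O
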